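**Retrosynthetic overview**
- Target ⇒ meso cis-2,5-diaryl-3,4-dimethyl-2,5-dihydrofuran (phenols as acetates): one syn H/OH addition to the ring alkene, anti to both aryl groups, sets all four stereocentres; a chiral borane chooses between the two enantiotopic alkene carbons.
- Dihydrofuran ⇒ aryl/alkenyl oxirane by copper-catalysed ring expansion (three-membered to five-membered ring).
- Oxirane ⇒ symmetric (1E,3E)-1,4-diaryl-2,3-dimethylbutadiene (mono-epoxidation) ⇒ 2,3-dimethylbutadiene + two aryl iodides (twofold Heck).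
- Aryl iodide ⇒ catechol (O-methylation, para-iodination, acetylation).
- Ring order: arene rings come from catechol; oxirane (step 5); dihydrofuran by ring expansion (step 6); its stereocentres last (step 7).

Assumption: the sense of induction in step 7 is assigned by extrapolating the empirical model for IpcBH2 with trisubstituted alkenes (reagent from (−)-α-pinene gives 10); if experiment shows the opposite sense, the reagent from (+)-α-pinene is used instead.

**Step 1**
Reactants: 1 catechol (benzene-1,2-diol)
Product: 2 guaiacol (2-methoxyphenol)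
Conditions: MeI (1.0 equiv), K2CO3 (1.0 equiv), acetone, reflux; 1 in 1.5-fold excess, recovered
Reagents that add atoms: iodomethane, CI
Why: Williamson ether synthesis (SN2 on MeI by the mono-phenoxide), with excess diol keeping dimethylation low; no stereocentre is formed.

**Step 2**
Reactants: 2 guaiacol
Product: 3 4-iodo-2-methoxyphenol
Conditions: N-iodosuccinimide (1.0 equiv), p-toluenesulfonic acid monohydrate (10 mol %), MeCN, 0 °C to rt
Reagents that add atoms: N-iodosuccinimide, O=C1CCC(=O)N1I
Why: electrophilic aromatic iodination goes para to the free hydroxyl, the strongest director, which is the position meta to OMe that the target needs; no stereocentre.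

**Step 3**
Reactants: 3 4-iodo-2-methoxyphenol
Product: 4 4-iodo-2-methoxyphenyl acetate
Conditions: Ac2O, pyridine, 4-(dimethylamino)pyridine (5 mol %), CH2Cl2, rt
Reagents that add atoms: acetic anhydride, CC(=O)OC(C)=O
Why: nucleophile-catalysed O-acylation; the acetate makes the arene electron-neutral so the later benzylic oxirane and ether carbons do not ionise, and it is removed in the alkaline peroxide work-up of step 7.

**Step 4**
Reactants: 4 4-iodo-2-methoxyphenyl acetate (2.2 equiv); 5 2,3-dimethylbuta-1,3-diene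
Product: 6 (1E,3E)-1,4-bis(4-acetoxy-3-methoxyphenyl)-2,3-dimethylbuta-1,3-diene
Conditions: Pd(OAc)2 (5 mol %), tetrabutylammonium chloride, KOAc, DMF, 80 °C, sealed tube
Reagents that add atoms: none
Why: twofold Mizoroki–Heck reaction, in which each aryl–palladium adds to a CH2 terminus and syn β-hydride elimination of a benzylic hydrogen from the allyl-palladium intermediate gives the conjugated alkene with aryl trans to the diene carbon, hence E,E.

**Step 5**
Reactants: 6 the (1E,3E)-diene
Product: 7 rac-(2R,3R)-2-(4-acetoxy-3-methoxyphenyl)-3-[(E)-1-(4-acetoxy-3-methoxyphenyl)prop-1-en-2-yl]-3-methyloxirane (aryl on C2 trans to the alkenyl group on C3)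
Conditions: mCPBA (1.0 equiv), NaHCO3, CH2Cl2, 0 °C
Reagents that add atoms: 3-chloroperbenzoic acid, OOC(=O)c1cccc(Cl)c1
Why: Prilezhaev epoxidation is concerted and stereospecific, so the E alkene gives the trans aryl/alkenyl oxirane (racemic, which does not matter because 8 is meso), and the monoepoxide dominates because the remaining alkene is less nucleophilic than the diene.

**Step 6**
Reactants: 7 the vinyl oxirane
Product: 8 meso-(2R,5S)-2,5-bis(4-acetoxy-3-methoxyphenyl)-3,4-dimethyl-2,5-dihydrofuran (aryl groups cis)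
Conditions: Cu(hfacac)2, copper bis(1,1,1,5,5,5-hexafluoropentane-2,4-dionate) (5 mol %), toluene, 120 °C, sealed tube
Reagents that add atoms: none
Why: copper-catalysed vinyl oxirane to 2,5-dihydrofuran ring expansion, a stereospecific formal 1,3-shift of the oxirane oxygen through an allylcopper alkoxide from the allylic oxirane carbon to the far alkene terminus on the same face, which for the E alkene and trans oxirane places the two aryl groups cis.

**Step 7**
Reactants: 8 the meso dihydrofuran
Product: 10 (2R,3S,4R,5R)-2,5-bis(4-hydroxy-3-methoxyphenyl)-3,4-dimethyltetrahydrofuran-3-ol (CNP0234919.1), via tertiary alkyl(isopinocampheyl)borane 9 (not isolated)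
Conditions: IpcBH2 (monoisopinocampheylborane prepared from (−)-α-pinene, 2.5 equiv), THF, 0 to 25 °C, 24–48 h; then NaOH, H2O2, MeOH/H2O, 0 °C to rt; NH4Cl to pH 6
Reagents that add atoms: hydrogen peroxide, OO (the hydroxyl oxygen of 10); monoisopinocampheylborane, C[C@@H]1[C@@H](B)C[C@H]2C[C@@H]1C2(C)C (boron and the C10 group, present in 9 only)
Why: Proposed new method: reagent-controlled desymmetrising hydroboration of a meso tetrasubstituted alkene, in which the four-centre syn B–H addition can only occur on the face anti to both aryl groups (fixing OH trans and both methyls cis to the aryls), the isopinocampheyl group differentiates the two enantiotopic alkene carbons (in the extrapolated model the methyl on the boron-bearing carbon sits in the pocket that holds H for trisubstituted alkenes), stereoretentive boron-to-oxygen 1,2-migration then gives the 3S carbinol and the same alkaline peroxide cleaves both aryl acetates; the closest known reactions are the asymmetric hydroboration of 2,5-dihydrofuran with Ipc2BH, of trisubstituted alkenes with IpcBH2, and the non-asymmetric hydroboration of tetrasubstituted alkenes with BH3.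

**Compound list**
1 | catechol (benzene-1,2-diol) | Oc1ccccc1O | starting material
2 | guaiacol (2-methoxyphenol) | COc1ccccc1O | intermediate
3 | 4-iodo-2-methoxyphenol | COc1cc(I)ccc1O | intermediate
4 | 4-iodo-2-methoxyphenyl acetate | COc1cc(I)ccc1OC(C)=O | intermediate
5 | 2,3-dimethylbuta-1,3-diene | C=C(C)C(C)=C | starting material
6 | (1E,3E)-1,4-bis(4-acetoxy-3-methoxyphenyl)-2,3-dimethylbuta-1,3-diene | CC(=O)Oc1ccc(/C=C(C)/C(C)=C/c2ccc(OC(C)=O)c(OC)c2)cc1OC | intermediate
7 | rac-(2R,3R)-2-(4-acetoxy-3-methoxyphenyl)-3-[(E)-1-(4-acetoxy-3-methoxyphenyl)prop-1-en-2-yl]-3-methyloxirane (racemate, one enantiomer drawn) | CC(=O)Oc1ccc([C@H]2O[C@]2(C)/C(C)=C/c3ccc(OC(C)=O)c(OC)c3)cc1OC | intermediate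
8 | meso-(2R,5S)-2,5-bis(4-acetoxy-3-methoxyphenyl)-3,4-dimethyl-2,5-dihydrofuran | CC(=O)Oc1ccc([C@@H]2O[C@H](c3ccc(OC(C)=O)c(OC)c3)C(C)=C2C)cc1OC | intermediate
9 | [2,5-bis(4-acetoxy-3-methoxyphenyl)-3,4-dimethyltetrahydrofuran-3-yl](isopinocampheyl)borane, boron on C3 where the hydroxyl of 10 will be, ring configuration as in 10 | CC(=O)Oc1ccc([C@H]2O[C@@H](c3ccc(OC(C)=O)c(OC)c3)[C@@H](C)[C@]2(C)[BH][C@H]4C[C@H]5C[C@@H]([C@@H]4C)C5(C)C)cc1OC | intermediate (not isolated)
10 | (2R,3S,4R,5R)-2,5-bis(4-hydroxy-3-methoxyphenyl)-3,4-dimethyltetrahydrofuran-3-ol | COc1cc([C@H]2O[C@@H](c3ccc(O)c(OC)c3)[C@@H](C)[C@]2(C)O)ccc1O | target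

**Totals**
Total steps: 7. Longest linear sequence: 7 (1 to 10); 5 enters at step 4.

**Steps most likely to fail**

Step 7 (the proposed new step). The hindered alkene may add IpcBH2 slowly, loss of α-pinene from the reagent would release achiral boranes and erode the ee, and the level and sense of induction are unproven. Fallback with known chemistry, from 8 back to 10: hydroboration with BH3·SMe2 (THF, 0 to 40 °C) and the same NaOH/H2O2 work-up gives the racemate, that is 10 together with (2S,3R,4S,5S)-2,5-bis(4-hydroxy-3-methoxyphenyl)-3,4-dimethyltetrahydrofuran-3-ol F6. Both phenols are then acylated with (1S)-(−)-camphanic chloride (Et3N, 4-(dimethylamino)pyridine, CH2Cl2, 0 °C; the tertiary alcohol stays free). This gives the bis[(1S,4R)-camphanate] of 10 F7 and the bis[(1S,4R)-camphanate] of the enantiomer F8, which are separated by crystallisation or chromatography. K2CO3 in MeOH on F7 returns 10.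

Step 6. The ring expansion could deliver the trans-2,5 isomer (which would lead to the C5 epimer of 10) or isomerise the oxirane to a β,γ-unsaturated ketone. Fallback, from 4 back to 8, with the cis geometry fixed by one SN2 inversion:
- Twofold direct C–H arylation of commercial 3,4-dimethylfuran with 4 (Pd(OAc)2, KOAc, DMA, 130 °C) gives 2,5-bis(4-acetoxy-3-methoxyphenyl)-3,4-dimethylfuran F3.
- mCPBA (CH2Cl2, 0 °C) opens the furan to (Z)-1,4-bis(4-acetoxy-3-methoxyphenyl)-2,3-dimethylbut-2-ene-1,4-dione F4.
- Corey–Bakshi–Shibata reduction of both ketones (the enantiomer of Me-CBS oxazaborolidine that delivers the (R,R)-diol, BH3·SMe2, THF, −20 °C) gives the C2-symmetric (1R,4R,2Z)-1,4-bis(4-acetoxy-3-methoxyphenyl)-2,3-dimethylbut-2-ene-1,4-diol F5; either antipode of the diol serves.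
- Mitsunobu cyclodehydration (PPh3, DIAD, THF, 0 °C) inverts one carbinol carbon and closes the ring to meso 8.

Step 4. β-Hydride elimination toward a methyl group, trapping of the allyl-palladium intermediate, or incomplete second arylation could lower the yield of the E,E-diene. Fallback, from 4 back to 6: Sonogashira coupling with propyne (Pd(PPh3)2Cl2, CuI, Et3N, THF, rt) gives 2-methoxy-4-(prop-1-yn-1-yl)phenyl acetate F1. Hydrozirconation with Cp2Zr(H)Cl (THF, rt) places zirconium on the methyl-bearing carbon to give the (E)-alkenylzirconocene chloride F2, which is not isolated. CuCl-mediated homocoupling of F2 with retention of alkene geometry gives 6.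

**Further compounds**
F1 | step 4 | 2-methoxy-4-(prop-1-yn-1-yl)phenyl acetate | CC#Cc1ccc(OC(C)=O)c(OC)c1
F2 | step 4 | chlorobis(cyclopentadienyl)[(E)-1-(4-acetoxy-3-methoxyphenyl)prop-1-en-2-yl]zirconium | C/C(=C\c1ccc(OC(C)=O)c(OC)c1)[Zr](Cl)(C1C=CC=C1)C1C=CC=C1
F3 | step 6 | 2,5-bis(4-acetoxy-3-methoxyphenyl)-3,4-dimethylfuran | Cc1c(C)c(-c2ccc(OC(C)=O)c(OC)c2)oc1-c1ccc(OC(C)=O)c(OC)c1
F4 | step 6 | (Z)-1,4-bis(4-acetoxy-3-methoxyphenyl)-2,3-dimethylbut-2-ene-1,4-dione | CC(=O)Oc1ccc(C(=O)/C(C)=C(C)\C(=O)c2ccc(OC(C)=O)c(OC)c2)cc1OC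
F5 | step 6 | (1R,4R,2Z)-1,4-bis(4-acetoxy-3-methoxyphenyl)-2,3-dimethylbut-2-ene-1,4-diol | CC(=O)Oc1ccc([C@@H](O)/C(C)=C(C)\[C@H](O)c2ccc(OC(C)=O)c(OC)c2)cc1OC
F6 | step 7 | (2S,3R,4S,5S)-2,5-bis(4-hydroxy-3-methoxyphenyl)-3,4-dimethyltetrahydrofuran-3-ol (enantiomer of 10) | COc1cc([C@@H]2O[C@H](c3ccc(O)c(OC)c3)[C@H](C)[C@@]2(C)O)ccc1O
F7 | step 7 | bis[(1S,4R)-camphanate] of 10 (both phenols esterified) | COc1cc([C@H]2O[C@@H](c3ccc(OC(=O)[C@@]45CC[C@@](C)(C(=O)O4)C5(C)C)c(OC)c3)[C@@H](C)[C@]2(C)O)ccc1OC(=O)[C@@]67CC[C@@](C)(C(=O)O6)C7(C)C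
F8 | step 7 | bis[(1S,4R)-camphanate] of F6 | COc1cc([C@@H]2O[C@H](c3ccc(OC(=O)[C@@]45CC[C@@](C)(C(=O)O4)C5(C)C)c(OC)c3)[C@H](C)[C@@]2(C)O)ccc1OC(=O)[C@@]67CC[C@@](C)(C(=O)O6)C7(C)C
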